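**Plan**

Numbering (germacrane): ring carbons C1–C10; lactone O–C6, C7, C11(=C13H2), C12(=O); C14 is the exocyclic CH2 on C10; C15 is the CH2OAc carbon on C4; C3' is the side-chain carbinol.
Retrosynthesis: cleave the O8 ester, then cut C6–C7 and C11–C12 of the lactone together (O6–C12 goes with them) to an acyclic C6 enal bearing a C7=C11=C13 terminal allene, plus CO; then cut C1–C10, C11–C13 and C4=C5.
Enabling feature: the cis-fused α-methylene-γ-butyrolactone O–C6–C7–C11(=C13H2)–C12(=O) on the ten-membered carbocycle is the retron of a hetero-Pauson–Khand [2+2+1] of an aldehyde (C6=O), the inner C=C of a terminal allene (C7=C11) and CO (C12); that reaction gives cis ring fusion.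
Forward: the chain is joined at C1–C10, the allene and the enal are unmasked, one cyclocarbonylation closes the ten-membered ring and the lactone together, and O8 acylation and deprotection finish.
Stereochemistry: C8 from a catalytic asymmetric 2-bromoallylation, C1 from a ligand-controlled Ni/Cr coupling, C6 and C7 in the key step (cis fusion from the metallacycle, facial choice from C8), C3' from the chiral pool, C4=C5 geometry from an (E)-selective Horner–Wadsworth–Emmons reaction.

Key step: step 14

Assumption: L is the chiral sulfonamide–oxazoline ligand N-[2-(4-isopropyl-4,5-dihydro-1,3-oxazol-2-yl)-6-methylphenyl]methanesulfonamide; its sense of induction in steps 6 and 8 is taken by analogy with simple aldehydes, and the antipodal ligand would be used if a model study showed the opposite sense. All compounds marked starting material in the list are taken as commercially available.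

**Route**

Step 1
Reactants: 1 triethyl phosphonoacetate; 2 3-bromo-1,1-dimethoxypropane
Product: 3 ethyl 2-(diethoxyphosphoryl)-5,5-dimethoxypentanoate (racemic)
Conditions: NaH (1.0 equiv), 1 (1.5 equiv), DMSO, rt; then 2, 60 °C
Reagents that add atoms: none
Why: SN2 C-alkylation of the sodium phosphonoacetate anion by the primary bromide (malonate-type alkylation); the excess of 1 should hold back dialkylation.

Step 2
Reactants: 3 ethyl 2-(diethoxyphosphoryl)-5,5-dimethoxypentanoate; 4 2-[(4-methoxybenzyl)oxy]acetaldehyde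
Product: 5 ethyl (E)-2-(3,3-dimethoxypropyl)-4-[(4-methoxybenzyl)oxy]but-2-enoate
Conditions: NaH, THF, 0 °C; then 4, 0 °C → rt
Reagents that add atoms: none
Why: Horner–Wadsworth–Emmons olefination; α-alkyl phosphonoacetates should give the (E)-enoate (ester trans to the aldehyde residue), which places C6 cis to the C3 chain and trans to C15, the ring-cis C4=C5 geometry of the target.

Step 3
Reactants: 5 ethyl (E)-2-(3,3-dimethoxypropyl)-4-[(4-methoxybenzyl)oxy]but-2-enoate
Product: 6 (E)-2-(3,3-dimethoxypropyl)-4-[(4-methoxybenzyl)oxy]but-2-en-1-ol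
Conditions: iBu2AlH (2.3 equiv), CH2Cl2, −78 °C; potassium sodium tartrate work-up
Reagents that add atoms: none
Why: 1,2-reduction of the α,β-unsaturated ester to the allylic alcohol by the aluminium hydride, which should leave the acetal, the PMB ether and the olefin geometry untouched.

Step 4
Reactants: 6 (E)-2-(3,3-dimethoxypropyl)-4-[(4-methoxybenzyl)oxy]but-2-en-1-ol
Product: 7 (E)-2-(3,3-dimethoxypropyl)-4-[(4-methoxybenzyl)oxy]but-2-en-1-yl acetate
Conditions: Ac2O, pyridine, DMAP (cat.), CH2Cl2, 0 °C → rt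
Reagents that add atoms: acetic anhydride, CC(=O)OC(C)=O
Why: O-acetylation installs the C15 acetate of the target at a point after which no hydride or strongly basic reagent meets this chain.

Step 5
Reactants: 7 (E)-2-(3,3-dimethoxypropyl)-4-[(4-methoxybenzyl)oxy]but-2-en-1-yl acetate
Product: 8 (E)-4-[(4-methoxybenzyl)oxy]-2-(3-oxopropyl)but-2-en-1-yl acetate
Conditions: TsOH·H2O (10 mol%), acetone/H2O (10:1), rt
Reagents that add atoms: water, O
Why: acid-catalysed hydrolysis of the dimethyl acetal unmasks the C1 aldehyde; the allylic acetate and the PMB ether should be stable to dilute acid.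

Step 6
Reactants: 9 3-(trimethylsilyl)prop-2-ynal; 10 2,3-dibromopropene
Product: 11 (S)-5-bromo-1-(trimethylsilyl)hex-5-en-1-yn-3-ol
Conditions: CrCl2 (10 mol%), ligand L (12 mol%), Et3N (20 mol%), Mn powder (2 equiv), Cp2ZrCl2 (1.2 equiv), THF, 0 °C → rt; aqueous work-up
Reagents that add atoms: none
Why: catalytic asymmetric Nozaki–Hiyama 2-haloallylation; low-valent chromium should insert only into the allylic C–Br bond of 10 and the 2-bromoallylchromium adds to the ynal inside the chiral sulfonamide complex, setting C8 (S) by catalyst control while the vinyl bromide is kept for step 8.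

Step 7
Reactants: 11 (S)-5-bromo-1-(trimethylsilyl)hex-5-en-1-yn-3-ol
Product: 12 (S)-[(5-bromo-1-(trimethylsilyl)hex-5-en-1-yn-3-yl)oxy]triethylsilane
Conditions: Et3SiCl, imidazole, CH2Cl2, 0 °C
Reagents that add atoms: chlorotriethylsilane, CC[Si](Cl)(CC)CC
Why: silylation of the propargylic alcohol gives a C8 ether that can later be removed in the presence of the C1 tert-butyldimethylsilyl ether.

Step 8
Reactants: 8 (E)-4-[(4-methoxybenzyl)oxy]-2-(3-oxopropyl)but-2-en-1-yl acetate; 12 (S)-[(5-bromo-1-(trimethylsilyl)hex-5-en-1-yn-3-yl)oxy]triethylsilane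
Product: 13 (E)-2-[(3R,6S)-3-hydroxy-4-methylidene-6-[(triethylsilyl)oxy]-8-(trimethylsilyl)oct-7-yn-1-yl]-4-[(4-methoxybenzyl)oxy]but-2-en-1-yl acetate
Conditions: CrCl2 (15 mol%), ligand L (17 mol%), Et3N, NiCl2(2,9-dimethyl-1,10-phenanthroline) (3 mol%), Mn powder, Cp2ZrCl2 (1.5 equiv), LiCl, MeCN, rt
Reagents that add atoms: none
Why: Nozaki–Hiyama–Kishi coupling; the nickel co-catalyst activates the C10–Br bond, the alkenyl group passes to chromium and adds to the C1 aldehyde inside the chiral sulfonamide complex, which should set C1 (R) by ligand control because C8 is too remote to direct.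

Step 9
Reactants: 13 the C1 allylic alcohol from step 8
Product: 14 (E)-2-[(3R,6S)-3-[(tert-butyldimethylsilyl)oxy]-4-methylidene-6-[(triethylsilyl)oxy]-8-(trimethylsilyl)oct-7-yn-1-yl]-4-[(4-methoxybenzyl)oxy]but-2-en-1-yl acetate
Conditions: tBuMe2SiOTf, 2,6-lutidine, CH2Cl2, −78 → 0 °C
Reagents that add atoms: tert-butyldimethylsilyl trifluoromethanesulfonate, CC(C)(C)[Si](C)(C)OS(=O)(=O)C(F)(F)F
Why: silyl triflate silylation of the secondary allylic alcohol gives the C1 ether that is kept until the last step.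

Step 10
Reactants: 14 the bis-silyl ether silylalkyne from step 9
Product: 15 (E)-2-[(3R,6S)-3-[(tert-butyldimethylsilyl)oxy]-4-methylidene-6-[(triethylsilyl)oxy]oct-7-yn-1-yl]-4-[(4-methoxybenzyl)oxy]but-2-en-1-yl acetate
Conditions: AgNO3 (10 mol%), acetone/H2O (10:1), rt
Reagents that add atoms: none
Why: silver-catalysed protiodesilylation of the alkynyl–silicon bond (through the silver acetylide) should spare the O-silyl ethers and the acetate that a basic methanolysis would cleave.

Step 11
Reactants: 15 the terminal alkyne from step 10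
Product: 17 (E)-2-[(3R,6S)-3-[(tert-butyldimethylsilyl)oxy]-4-methylidene-6-[(triethylsilyl)oxy]nona-7,8-dien-1-yl]-4-[(4-methoxybenzyl)oxy]but-2-en-1-yl acetate, via Mannich base 16 (not isolated)
Conditions: (CH2O)n, CuI (0.5 equiv), Cy2NH (1.8 equiv), 1,4-dioxane, reflux
Reagents that add atoms: paraformaldehyde (formaldehyde), C=O
Why: Crabbé homologation; the copper-catalysed Mannich reaction gives propargylic amine 16, whose copper-assisted 1,5-hydride shift with loss of the imine turns the alkyne into the terminal allene and adds C13 without touching C8.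

Step 12
Reactants: 17 the allene from step 11
Product: 18 (E)-2-[(3R,6S)-3-[(tert-butyldimethylsilyl)oxy]-4-methylidene-6-[(triethylsilyl)oxy]nona-7,8-dien-1-yl]-4-hydroxybut-2-en-1-yl acetate
Conditions: DDQ, CH2Cl2/pH 7 buffer (10:1), 0 °C
Reagents that add atoms: none
Why: oxidative cleavage of the PMB ether (benzylic hydride abstraction, then hydrolysis of the oxocarbenium ion) frees the C6 alcohol; silyl ethers, acetate and allene should be inert in the buffered medium.

Step 13
Reactants: 18 the C6 allylic alcohol from step 12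
Product: 19 (E)-2-[(3R,6S)-3-[(tert-butyldimethylsilyl)oxy]-4-methylidene-6-[(triethylsilyl)oxy]nona-7,8-dien-1-yl]-4-oxobut-2-en-1-yl acetate
Conditions: Dess–Martin periodinane, NaHCO3, CH2Cl2, 0 °C → rt
Reagents that add atoms: none
Why: Dess–Martin oxidation of the allylic alcohol to the enal under buffered conditions should keep the olefin geometry.

Step 14
Reactants: 19 the allenyl enal from step 13
Product: 20 (1R,6S,7S,8S)-15-acetoxy-1-[(tert-butyldimethylsilyl)oxy]-8-[(triethylsilyl)oxy]germacra-4,10(14),11(13)-trien-12,6-olide (6,7-cis lactone; C3 and C6 cis on C4=C5, E by CIP)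
Conditions: Ru3(CO)12 (5 mol%), CO (10 atm), 1,4-dioxane (0.003 M), 110 °C
Reagents that add atoms: carbon monoxide, [C-]#[O+]
Why: Proposed new method: zerovalent ruthenium carbonyl should bind the C6 aldehyde and the inner C7=C11 bond of the terminal allene and couple them oxidatively (C6–C7 bond) to a 2-oxaruthenacyclopentane bearing the exocyclic C11=C13 methylene, CO then inserts into the Ru–C11 bond (C11–C12 bond) and acyl–alkoxide reductive elimination (O6–C12) releases the α-methylene-γ-butyrolactone and the catalyst. The closest known reaction type is the Ru3(CO)12-catalysed (or Mo(CO)6-mediated) hetero-Pauson–Khand cyclocarbonylation of allenyl aldehydes, shown so far only where a five- or six-membered carbocycle forms, so closure of a ten-membered ring is the untested extension. The ten-membered carbocycle closes in the oxidative coupling by exo attack of C6 on the inner allene carbon, eased by the ring-cis C4=C5 bond and the sp2 centres C4, C5 and C10 that remove rotors and transannular hydrogens, and the five-membered lactone closes as the formal [2+2+1] by CO insertion and C–O reductive elimination. C6 and C7 are set together with H6 and H7 cis, because both new bonds form within one five-membered metallacycle whose tether lies on a single face, as in the known bicyclic cases; C7 is set relative to C8 by the inside-alkoxy arrangement known from cycloadditions to chiral allylic ethers (C9 anti to the forming C6–C7 bond, the C8–O bond near the allene axis where an allene causes no 1,3-allylic strain, H8 outside), which leads to the 7S,8S array. The step needs chemoselectivity for the aldehyde/allene pair over the C10=C14 alkene, the enal C=C and the allylic acetate, which the stronger binding of a terminal allene and an aldehyde to ruthenium carbonyl should give, and it needs ring closure to outrun oligomerisation, which the high dilution addresses.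

Step 15
Reactants: 20 the protected cis-lactone from step 14
Product: 21 (1R,6S,7R,8S)-15-acetoxy-1-[(tert-butyldimethylsilyl)oxy]-8-hydroxygermacra-4,10(14),11(13)-trien-12,6-olide
Conditions: HF·pyridine, pyridine, THF, 0 °C
Reagents that add atoms: none
Why: fluoride cleavage of the secondary triethylsilyl ether should be much faster than that of the secondary tert-butyldimethylsilyl ether, and the pyridine buffer should keep the free C8 carbinol from translactonising.

Step 16
Reactants: 22 (R)-4-hydroxydihydrofuran-2(3H)-one [(R)-3-hydroxy-γ-butyrolactone]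
Product: 23 (3R,4R)-3-[(dimethylamino)methyl]-4-hydroxydihydrofuran-2(3H)-one
Conditions: LiN(iPr)2 (2.2 equiv), THF, −78 °C; then CH2=NMe2+ I−, −78 → 0 °C
Reagents that add atoms: N,N-dimethylmethyleneiminium iodide (Eschenmoser's salt), C=[N+](C)C.[I-]
Why: Fráter–Seebach-type dianion formation (the alkoxide blocks β-elimination) and Mannich reaction with the iminium salt; attack anti to the alkoxide should give the trans product, and this new centre is removed in step 17.

Step 17
Reactants: 23 the Mannich base from step 16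
Product: 25 (R)-4-hydroxy-3-methylidenedihydrofuran-2(3H)-one, via ammonium iodide 24 (not isolated)
Conditions: MeI, MeOH, rt; then NaHCO3 (aq.), CH2Cl2, rt
Reagents that add atoms: none
Why: exhaustive N-methylation and base-induced β-elimination of trimethylamine (Eschenmoser methylenation) give the α-methylene lactone without involving the carbinol centre.

Step 18
Reactants: 25 (R)-4-hydroxy-3-methylidenedihydrofuran-2(3H)-one
Product: 26 methyl 2-[(4R)-2,2-dimethyl-1,3-dioxolan-4-yl]prop-2-enoate
Conditions: Me2C(OMe)2, MeOH, TsOH·H2O (cat.), rt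
Reagents that add atoms: 2,2-dimethoxypropane, COC(C)(C)OC; methanol, CO
Why: acid-catalysed methanolysis of the lactone is driven forward by trapping the freed 1,2-diol as its acetonide (transketalisation).

Step 19
Reactants: 26 methyl 2-[(4R)-2,2-dimethyl-1,3-dioxolan-4-yl]prop-2-enoate
Product: 27 2-[(4R)-2,2-dimethyl-1,3-dioxolan-4-yl]prop-2-enoic acid
Conditions: LiOH (1.5 equiv), THF/H2O (3:1), 0 °C; then 1 M HCl to pH 3, 0 °C
Reagents that add atoms: lithium hydroxide, [Li+].[OH-]
Why: saponification of the methyl ester; the acetonide should survive the brief cold acidification.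

Step 20
Reactants: 21 the C8 alcohol from step 15; 27 2-[(4R)-2,2-dimethyl-1,3-dioxolan-4-yl]prop-2-enoic acid
Product: 29 (1R,6S,7R,8S)-15-acetoxy-1-[(tert-butyldimethylsilyl)oxy]-8-[2-[(4R)-2,2-dimethyl-1,3-dioxolan-4-yl]prop-2-enoyloxy]germacra-4,10(14),11(13)-trien-12,6-olide, via mixed anhydride 28 (not isolated)
Conditions: 27, 2,4,6-trichlorobenzoyl chloride, Et3N, toluene, rt; then 21, DMAP, rt
Reagents that add atoms: none
Why: Yamaguchi esterification; the mixed anhydride is attacked at the less hindered acryloyl carbonyl through the acylpyridinium, which should acylate the hindered C8 carbinol with retention at C8.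

Step 21
Reactants: 29 the protected ester from step 20
Product: 30 (1R,6S,7R,8S)-15-acetoxy-8-[(3R)-3,4-dihydroxy-2-methylidenebutanoyloxy]-1-hydroxygermacra-4,10(14),11(13)-trien-12,6-olide (CNP0245550.1)
Conditions: CF3CO2H/H2O (9:1), CH2Cl2, 0 °C
Reagents that add atoms: none
Why: acid hydrolysis removes the acetonide and the tert-butyldimethylsilyl ether in one operation; the allylic acetate, the acrylate and the α-methylene lactone should be stable to cold aqueous acid.

**Compound list**

1 | triethyl phosphonoacetate | CCOC(=O)CP(=O)(OCC)OCC | starting material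
2 | 3-bromo-1,1-dimethoxypropane | COC(CCBr)OC | starting material
3 | ethyl 2-(diethoxyphosphoryl)-5,5-dimethoxypentanoate (racemic) | CCOC(=O)C(CCC(OC)OC)P(=O)(OCC)OCC | intermediate
4 | 2-[(4-methoxybenzyl)oxy]acetaldehyde | COc1ccc(COCC=O)cc1 | starting material
5 | ethyl (E)-2-(3,3-dimethoxypropyl)-4-[(4-methoxybenzyl)oxy]but-2-enoate | CCOC(=O)/C(CCC(OC)OC)=C/COCc1ccc(OC)cc1 | intermediate
6 | (E)-2-(3,3-dimethoxypropyl)-4-[(4-methoxybenzyl)oxy]but-2-en-1-ol | OC/C(CCC(OC)OC)=C/COCc1ccc(OC)cc1 | intermediate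
7 | (E)-2-(3,3-dimethoxypropyl)-4-[(4-methoxybenzyl)oxy]but-2-en-1-yl acetate | CC(=O)OC/C(CCC(OC)OC)=C/COCc1ccc(OC)cc1 | intermediate
8 | (E)-4-[(4-methoxybenzyl)oxy]-2-(3-oxopropyl)but-2-en-1-yl acetate | CC(=O)OC/C(CCC=O)=C/COCc1ccc(OC)cc1 | intermediate
9 | 3-(trimethylsilyl)prop-2-ynal | C[Si](C)(C)C#CC=O | starting material
10 | 2,3-dibromopropene | C=C(Br)CBr | starting material
11 | (S)-5-bromo-1-(trimethylsilyl)hex-5-en-1-yn-3-ol | C=C(Br)C[C@H](O)C#C[Si](C)(C)C | intermediate
12 | (S)-[(5-bromo-1-(trimethylsilyl)hex-5-en-1-yn-3-yl)oxy]triethylsilane | C=C(Br)C[C@H](O[Si](CC)(CC)CC)C#C[Si](C)(C)C | intermediate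
13 | (E)-2-[(3R,6S)-3-hydroxy-4-methylidene-6-[(triethylsilyl)oxy]-8-(trimethylsilyl)oct-7-yn-1-yl]-4-[(4-methoxybenzyl)oxy]but-2-en-1-yl acetate | CC(=O)OC/C(CC[C@@H](O)C(=C)C[C@H](O[Si](CC)(CC)CC)C#C[Si](C)(C)C)=C/COCc1ccc(OC)cc1 | intermediate
14 | (E)-2-[(3R,6S)-3-[(tert-butyldimethylsilyl)oxy]-4-methylidene-6-[(triethylsilyl)oxy]-8-(trimethylsilyl)oct-7-yn-1-yl]-4-[(4-methoxybenzyl)oxy]but-2-en-1-yl acetate | CC(=O)OC/C(CC[C@@H](O[Si](C)(C)C(C)(C)C)C(=C)C[C@H](O[Si](CC)(CC)CC)C#C[Si](C)(C)C)=C/COCc1ccc(OC)cc1 | intermediate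
15 | (E)-2-[(3R,6S)-3-[(tert-butyldimethylsilyl)oxy]-4-methylidene-6-[(triethylsilyl)oxy]oct-7-yn-1-yl]-4-[(4-methoxybenzyl)oxy]but-2-en-1-yl acetate | CC(=O)OC/C(CC[C@@H](O[Si](C)(C)C(C)(C)C)C(=C)C[C@H](O[Si](CC)(CC)CC)C#C)=C/COCc1ccc(OC)cc1 | intermediate
16 | (E)-2-[(3R,6S)-3-[(tert-butyldimethylsilyl)oxy]-9-(dicyclohexylamino)-4-methylidene-6-[(triethylsilyl)oxy]non-7-yn-1-yl]-4-[(4-methoxybenzyl)oxy]but-2-en-1-yl acetate | CC(=O)OC/C(CC[C@@H](O[Si](C)(C)C(C)(C)C)C(=C)C[C@H](O[Si](CC)(CC)CC)C#CCN(C1CCCCC1)C1CCCCC1)=C/COCc1ccc(OC)cc1 | intermediate (not isolated)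
17 | (E)-2-[(3R,6S)-3-[(tert-butyldimethylsilyl)oxy]-4-methylidene-6-[(triethylsilyl)oxy]nona-7,8-dien-1-yl]-4-[(4-methoxybenzyl)oxy]but-2-en-1-yl acetate | CC(=O)OC/C(CC[C@@H](O[Si](C)(C)C(C)(C)C)C(=C)C[C@H](O[Si](CC)(CC)CC)C=C=C)=C/COCc1ccc(OC)cc1 | intermediate
18 | (E)-2-[(3R,6S)-3-[(tert-butyldimethylsilyl)oxy]-4-methylidene-6-[(triethylsilyl)oxy]nona-7,8-dien-1-yl]-4-hydroxybut-2-en-1-yl acetate | CC(=O)OC/C(CC[C@@H](O[Si](C)(C)C(C)(C)C)C(=C)C[C@H](O[Si](CC)(CC)CC)C=C=C)=C/CO | intermediate
19 | (E)-2-[(3R,6S)-3-[(tert-butyldimethylsilyl)oxy]-4-methylidene-6-[(triethylsilyl)oxy]nona-7,8-dien-1-yl]-4-oxobut-2-en-1-yl acetate | CC(=O)OC/C(CC[C@@H](O[Si](C)(C)C(C)(C)C)C(=C)C[C@H](O[Si](CC)(CC)CC)C=C=C)=C/C=O | intermediate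
20 | (1R,6S,7S,8S)-15-acetoxy-1-[(tert-butyldimethylsilyl)oxy]-8-[(triethylsilyl)oxy]germacra-4,10(14),11(13)-trien-12,6-olide | C=C1C(=O)O[C@H]2/C=C(/COC(C)=O)CC[C@@H](O[Si](C)(C)C(C)(C)C)C(=C)C[C@H](O[Si](CC)(CC)CC)[C@@H]12 | intermediate
21 | (1R,6S,7R,8S)-15-acetoxy-1-[(tert-butyldimethylsilyl)oxy]-8-hydroxygermacra-4,10(14),11(13)-trien-12,6-olide | C=C1C(=O)O[C@H]2/C=C(/COC(C)=O)CC[C@@H](O[Si](C)(C)C(C)(C)C)C(=C)C[C@H](O)[C@@H]12 | intermediate
22 | (R)-4-hydroxydihydrofuran-2(3H)-one | O=C1C[C@@H](O)CO1 | starting material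
23 | (3R,4R)-3-[(dimethylamino)methyl]-4-hydroxydihydrofuran-2(3H)-one | O=C1[C@H](CN(C)C)[C@@H](O)CO1 | intermediate
24 | [(3R,4R)-4-hydroxy-2-oxotetrahydrofuran-3-yl]-N,N,N-trimethylmethanaminium iodide | O=C1[C@H](C[N+](C)(C)C)[C@@H](O)CO1.[I-] | intermediate (not isolated)
25 | (R)-4-hydroxy-3-methylidenedihydrofuran-2(3H)-one | O=C1C(=C)[C@@H](O)CO1 | intermediate
26 | methyl 2-[(4R)-2,2-dimethyl-1,3-dioxolan-4-yl]prop-2-enoate | C=C(C(=O)OC)[C@@H]1COC(C)(C)O1 | intermediate
27 | 2-[(4R)-2,2-dimethyl-1,3-dioxolan-4-yl]prop-2-enoic acid | C=C(C(=O)O)[C@@H]1COC(C)(C)O1 | intermediate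
28 | 2-[(4R)-2,2-dimethyl-1,3-dioxolan-4-yl]prop-2-enoic 2,4,6-trichlorobenzoic anhydride | C=C(C(=O)OC(=O)c1c(Cl)cc(Cl)cc1Cl)[C@@H]1COC(C)(C)O1 | intermediate (not isolated)
29 | (1R,6S,7R,8S)-15-acetoxy-1-[(tert-butyldimethylsilyl)oxy]-8-[2-[(4R)-2,2-dimethyl-1,3-dioxolan-4-yl]prop-2-enoyloxy]germacra-4,10(14),11(13)-trien-12,6-olide | C=C1C(=O)O[C@H]2/C=C(/COC(C)=O)CC[C@@H](O[Si](C)(C)C(C)(C)C)C(=C)C[C@H](OC(=O)C(=C)[C@@H]3COC(C)(C)O3)[C@@H]12 | intermediate
30 | (1R,6S,7R,8S)-15-acetoxy-8-[(3R)-3,4-dihydroxy-2-methylidenebutanoyloxy]-1-hydroxygermacra-4,10(14),11(13)-trien-12,6-olide | C=C1C(=O)O[C@H]2/C=C(/COC(C)=O)CC[C@@H](O)C(=C)C[C@H](OC(=O)C(=C)[C@@H](O)CO)[C@@H]12 | target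

**Step count and risks**

Total steps: 21. Longest linear sequence: 15 (steps 1–5, 8–15, 20, 21).

Step 14 (proposed new method). What may go wrong: oligomerisation outrunning the ten-membered ring closure; poor cis/trans control at the ring fusion; poor facial selectivity at the allene relative to C8; the catalyst being held by the conjugated enal. Fallback with known reaction types, setting out from 19 and returning at 20: palladium-catalysed silastannylation of the allene with Me3SiSnBu3 ([Pd(C3H5)Cl]2 cat., THF, high dilution) puts tin on C13 and silicon on C11, and the allylstannane so formed adds through C7 to the C6 aldehyde (the tandem silastannylation–allyl addition known for allenyl aldehydes). After work-up this should give the macrocyclic cis-homoallylic alcohol with a 1-(trimethylsilyl)vinyl group on C7, F1. Iododesilylation (N-iodosuccinimide, (CF3)2CHOH, 0 °C) should give the vinyl iodide F2, and palladium-catalysed carbonylative lactonisation (Pd(PPh3)4, CO 1 atm, Et3N, MeCN, 50 °C) closes the lactone to 20.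

Step 8. What may go wrong: weak ligand control of the aldehyde face, giving poor selectivity at C1. Fallback, setting out from 8 and 12 and returning at 13: coupling without chiral ligand (CrCl2, NiCl2 cat., DMSO, rt) gives 13 together with its C1 epimer F3; Dess–Martin oxidation of the mixture gives the enone F4; Corey–Bakshi–Shibata reduction ((S)-2-methyl-CBS-oxazaborolidine, catecholborane, toluene, −78 °C), with the alkenyl group as the large substituent, should return 13.

Step 6. What may go wrong: low enantioselectivity of the chromium-catalysed 2-bromoallylation on this ynal. Fallback, setting out from 9 and 10 and returning at 11: Barbier allylation without stereocontrol (In powder, THF/H2O, rt) gives the racemic alcohol F5; Dess–Martin oxidation gives the ynone F6; Noyori transfer hydrogenation (RuCl[(S,S)-TsDPEN](p-cymene), iPrOH, rt) should return 11.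

**Further compounds**

F1 | step 14 | (1R,8S)-15-acetoxy-1-[(tert-butyldimethylsilyl)oxy]-6-hydroxy-8-[(triethylsilyl)oxy]-7-[1-(trimethylsilyl)ethenyl] ten-membered carbocycle with the C6 and C7 configuration of 20 | O[C@H]1/C=C(/COC(C)=O)CC[C@@H](O[Si](C)(C)C(C)(C)C)C(=C)C[C@H](O[Si](CC)(CC)CC)[C@H]1C(=C)[Si](C)(C)C
F2 | step 14 | the corresponding 7-(1-iodoethenyl) alcohol | O[C@H]1/C=C(/COC(C)=O)CC[C@@H](O[Si](C)(C)C(C)(C)C)C(=C)C[C@H](O[Si](CC)(CC)CC)[C@H]1C(=C)I
F3 | step 8 | (E)-2-[(3S,6S)-3-hydroxy-4-methylidene-6-[(triethylsilyl)oxy]-8-(trimethylsilyl)oct-7-yn-1-yl]-4-[(4-methoxybenzyl)oxy]but-2-en-1-yl acetate (C1 epimer of 13) | CC(=O)OC/C(CC[C@H](O)C(=C)C[C@H](O[Si](CC)(CC)CC)C#C[Si](C)(C)C)=C/COCc1ccc(OC)cc1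
F4 | step 8 | (E)-2-[(6S)-4-methylidene-3-oxo-6-[(triethylsilyl)oxy]-8-(trimethylsilyl)oct-7-yn-1-yl]-4-[(4-methoxybenzyl)oxy]but-2-en-1-yl acetate | CC(=O)OC/C(CCC(=O)C(=C)C[C@H](O[Si](CC)(CC)CC)C#C[Si](C)(C)C)=C/COCc1ccc(OC)cc1
F5 | step 6 | 5-bromo-1-(trimethylsilyl)hex-5-en-1-yn-3-ol (racemic) | C=C(Br)CC(O)C#C[Si](C)(C)C
F6 | step 6 | 5-bromo-1-(trimethylsilyl)hex-5-en-1-yn-3-one | C=C(Br)CC(=O)C#C[Si](C)(C)C
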